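**Plan**

Numbering: ring B = C1-C4, C4a, C11a; diaryl ether O5; ring A = C5a, C6-C9, C9a; lactone O10-C11(=O); pyran O1' on C8, C4' on C9.
Feature exploited: on ring B the ether oxygen O5 (on C4a) and the lactone carbon C11 (on C11a) sit on adjacent carbons, with the C4 prenyl group beside C4a and the C1 oxygen beside C11a. A C4a-C11a aryne polarised by the C1 oxygen can take up a nucleophile and an electrophile in exactly this 1,2-pattern.
Retrosynthesis: cut the lactone bond O10-C11 first, then C4a-O5 and C11a-C11 together. This leaves a ring A phenol, a ring B 2-silylaryl triflate and CO2.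
Forward, ring A: tetramethoxybenzene is prenylated and oxidised to the dihydroxyquinone, and the pyran closes by a Knoevenagel/oxa-6π sequence. The quinone level then tells C5a-O (temporary allyl) from C7-O and C9a-O (MOM).
Forward, ring B: phloroglucinol bis-MOM ether, as its carbamate, takes silicon at C11a and prenyl at C4 in two directed metalations and is then made into the triflate.
Assembly: union in the aryne step (no ring formed), MOM removal, and the seven-membered lactone last. The target has no stereocentre and no stereogenic alkene, so no stereocontrol is needed.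

Key step: step 14

Assumption: the hydroxy-pyranoquinone made in step 4 is taken to react as its more stable para-quinone tautomer (C7=O, C9a=O, C5a-OH), and the exocyclic alkene geometry of the transient oxatriene is left open because it equilibrates by reversible amine addition.

**Ring A (steps 1-7)**

Step 1
Reactants: 1 1,2,4,5-tetramethoxybenzene; 2 prenyl bromide (1-bromo-3-methylbut-2-ene)
Product: 4 1,2,4,5-tetramethoxy-3-(3-methylbut-2-enyl)benzene, via aryllithium 3 (not isolated)
Conditions: n-BuLi, TMEDA, THF, 0 °C; then 2, -78 °C → rt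
Reagents that add atoms: prenyl bromide 2, CC(C)=CCBr
Why: Directed ortho-metalation between two methoxy groups (both free ring positions are equivalent) followed by SN2 alkylation of the aryllithium with the allylic bromide is the standard entry to 3-alkyl-1,2,4,5-tetramethoxybenzenes.

Step 2
Reactants: 4 1,2,4,5-tetramethoxy-3-(3-methylbut-2-enyl)benzene
Product: 5 2,5-dimethoxy-3-(3-methylbut-2-enyl)-1,4-benzoquinone
Conditions: (NH4)2Ce(NO3)6, MeCN/H2O, 0 °C
Reagents that add atoms: water, O
Why: Oxidative demethylation of a para-dimethoxyarene by tetravalent cerium is fast at 0 °C, spares trisubstituted alkenes, and can give only one quinone because the two para-dimethoxy pairs of 4 are related by symmetry.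

Step 3
Reactants: 5 2,5-dimethoxy-3-(3-methylbut-2-enyl)-1,4-benzoquinone
Product: 6 2,5-dihydroxy-3-(3-methylbut-2-enyl)-1,4-benzoquinone
Conditions: NaOH, EtOH/H2O, 60 °C; then cold dilute HCl
Reagents that add atoms: sodium hydroxide, [Na+].[OH-]
Why: The methoxy groups of 5 are vinylogous esters and are exchanged for hydroxide by conjugate addition-elimination (vinylogous saponification), the usual last step towards 3-alkyl-2,5-dihydroxybenzoquinones, while cold dilute acid in the work-up avoids cyclisation of the prenyl group.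

Step 4
Reactants: 6 2,5-dihydroxy-3-(3-methylbut-2-enyl)-1,4-benzoquinone; 7 3-methylbut-2-enal
Product: 9 6-hydroxy-2,2-dimethyl-7-(3-methylbut-2-enyl)-2H-chromene-5,8-dione, via oxatriene 8 (not isolated)
Conditions: 7, ethylenediammonium diacetate (10 mol %), toluene, 80 °C
Reagents that add atoms: 3-methylbut-2-enal 7, CC(C)=CC=O
Why: Amine-salt-catalysed Knoevenagel condensation at the only free ring carbon (C9) gives oxatriene 8, which closes the pyran by oxa-6π electrocyclisation, a domino sequence well known for hydroxyquinones and enals, and closure through either flanking oxygen leads to the same compound because 6 is symmetric about its C6-C9 axis.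

Step 5
Reactants: 9 6-hydroxy-2,2-dimethyl-7-(3-methylbut-2-enyl)-2H-chromene-5,8-dione
Product: 10 6-(allyloxy)-2,2-dimethyl-7-(3-methylbut-2-enyl)-2H-chromene-5,8-dione
Conditions: allyl bromide, K2CO3, DMF, rt
Reagents that add atoms: allyl bromide, C=CCBr
Why: Williamson-type O-alkylation of the acidic hydroxyquinone (a vinylogous carboxylic acid) with K2CO3 in DMF gives the 2-alkoxy-1,4-quinone, as with lapachol-type substrates, and C-alkylation is disfavoured because C6 already carries the prenyl group.

Step 6
Reactants: 10 6-(allyloxy)-2,2-dimethyl-7-(3-methylbut-2-enyl)-2H-chromene-5,8-dione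
Product: 12 6-(allyloxy)-5,8-bis(methoxymethoxy)-2,2-dimethyl-7-(3-methylbut-2-enyl)-2H-chromene, via hydroquinone 11 (not isolated)
Conditions: Na2S2O4, THF/H2O, rt, Ar; extract; then MOMCl, i-Pr2NEt, CH2Cl2, 0 → 40 °C
Reagents that add atoms: chloromethyl methyl ether (MOMCl), COCCl
Why: Quinone reduction with Na2S2O4 turns the two carbonyls, and only these, into the C7 and C9a phenols, which are capped at once as MOM ethers (acetal formation with MOMCl and a hindered amine) before air can reoxidise hydroquinone 11, so the oxidation level of 10 differentiates the three oxygens.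

Step 7
Reactants: 12 6-(allyloxy)-5,8-bis(methoxymethoxy)-2,2-dimethyl-7-(3-methylbut-2-enyl)-2H-chromene
Product: 13 ring A phenol 5,8-bis(methoxymethoxy)-2,2-dimethyl-7-(3-methylbut-2-enyl)-2H-chromen-6-ol
Conditions: Pd(PPh3)4 (5 mol %), morpholine, THF, rt, Ar
Reagents that add atoms: none
Why: Tsuji-Trost-type deallylation through a π-allyl complex of divalent palladium, with morpholine as allyl acceptor, frees the C5a phenol under neutral conditions that leave MOM ethers, prenyl group and chromene alkene untouched.

**Ring B (steps 8-13)**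

Step 8
Reactants: 14 phloroglucinol
Product: 15 3,5-bis(methoxymethoxy)phenol
Conditions: MOMCl (2 equiv), i-Pr2NEt, DMF, 0 °C → rt
Reagents that add atoms: chloromethyl methyl ether (MOMCl), COCCl
Why: Acetal-type O-alkylation of three equivalent hydroxyls with two equivalents of MOMCl is statistical, and the known bis-ether is separated by chromatography from the mono- and tris-ethers, which can be recycled.

Step 9
Reactants: 15 3,5-bis(methoxymethoxy)phenol
Product: 16 3,5-bis(methoxymethoxy)phenyl N,N-diethylcarbamate
Conditions: NaH, THF, 0 °C; ClC(O)NEt2, rt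
Reagents that add atoms: N,N-diethylcarbamoyl chloride, CCN(CC)C(=O)Cl
Why: O-Carbamoylation of the sodium phenoxide puts the strongest oxygen-based metalation-directing group on the oxygen that will become the C4a triflate.

Step 10
Reactants: 16 3,5-bis(methoxymethoxy)phenyl N,N-diethylcarbamate
Product: 18 3,5-bis(methoxymethoxy)-2-(trimethylsilyl)phenyl N,N-diethylcarbamate, via aryllithium 17 (not isolated)
Conditions: s-BuLi, TMEDA, THF, -78 °C; Me3SiCl, -78 °C → rt
Reagents that add atoms: chlorotrimethylsilane, C[Si](C)(C)Cl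
Why: Directed ortho-metalation takes one of the two equivalent positions between the carbamate and a MOM ether, where both directing groups cooperate, and the aryllithium is silylated at -78 °C before an anionic ortho-Fries shift can set in.

Step 11
Reactants: 18 3,5-bis(methoxymethoxy)-2-(trimethylsilyl)phenyl N,N-diethylcarbamate; 2 prenyl bromide
Product: 20 3,5-bis(methoxymethoxy)-2-(3-methylbut-2-enyl)-6-(trimethylsilyl)phenyl N,N-diethylcarbamate, via aryllithium 19 (not isolated)
Conditions: s-BuLi, TMEDA, THF, -78 °C; CuBr·SMe2 (10 mol %), 2, -78 → -20 °C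
Reagents that add atoms: prenyl bromide 2, CC(C)=CCBr
Why: A second directed ortho-metalation takes the remaining position ortho to the carbamate (C4), with silicon as blocking group on the other side, and copper-catalysed SN2 allylation forms the C4-prenyl bond, the prenyl group coming last so that no acidic benzylic-allylic CH2 is present during any metalation.

Step 12
Reactants: 20 3,5-bis(methoxymethoxy)-2-(3-methylbut-2-enyl)-6-(trimethylsilyl)phenyl N,N-diethylcarbamate
Product: 21 3,5-bis(methoxymethoxy)-2-(3-methylbut-2-enyl)-6-(trimethylsilyl)phenol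
Conditions: LiAlH4, THF, 0 °C → reflux; H2O quench
Reagents that add atoms: none
Why: Hydride reduction cleaves hindered aryl N,N-diethylcarbamates to phenols and does not touch aryl-silicon bonds, acetals or isolated alkenes.

Step 13
Reactants: 21 3,5-bis(methoxymethoxy)-2-(3-methylbut-2-enyl)-6-(trimethylsilyl)phenol
Product: 22 ring B silyl triflate 3,5-bis(methoxymethoxy)-2-(3-methylbut-2-enyl)-6-(trimethylsilyl)phenyl trifluoromethanesulfonate
Conditions: Tf2O, pyridine, CH2Cl2, 0 °C
Reagents that add atoms: trifluoromethanesulfonic anhydride, O=S(=O)(OS(=O)(=O)C(F)(F)F)C(F)(F)F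
Why: O-Sulfonylation of the phenol with Tf2O and pyridine is the standard last step towards 2-(trimethylsilyl)aryl triflates, and the base protects the MOM ethers from adventitious acid.

**Union and endgame (steps 14-16)**

Step 14
Reactants: 13 ring A phenol; 22 ring B silyl triflate; 23 carbon dioxide
Product: 28 seco-acid 2-{[5,8-bis(methoxymethoxy)-2,2-dimethyl-7-(3-methylbut-2-enyl)-2H-chromen-6-yl]oxy}-4,6-bis(methoxymethoxy)-3-(3-methylbut-2-enyl)benzoic acid, via potassium phenoxide 24 (not isolated), via aryne 25 (not isolated), via arylpotassium 26 (not isolated), via potassium carboxylate 27 (not isolated)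
Conditions: 13, KH (1.0 equiv), 18-crown-6, THF, 0 °C; CO2 (1 atm, solution saturated), dry KF, then 22 (0.8 equiv, slow addition), 0 °C → rt; cold dilute HCl to pH 4
Reagents that add atoms: carbon dioxide 23, O=C=O
Why: Proposed new method: fluoride attacks the C11a silyl group of 22 and expels the C4a triflate to give aryne 25, the proton-free phenoxide 24 adds through its C5a oxygen to C4a, and the arylpotassium 26 so generated at C11a is carboxylated by dissolved CO2 to carboxylate 27, so that C4a-O5 and C11a-C11 form in one operation with no transition metal involved. The closest known reaction types are the three-component coupling of arynes with amines and CO2 to give anthranilic acids, the fluoride-promoted O-arylation of hindered phenols with 2-silylaryl triflates, and the xanthone synthesis in which the aryl anion left by phenoxide addition to an aryne is caught by an ester carbonyl; the combination of phenoxide, aryne and CO2 has not been demonstrated. No ring closes and no stereocentre is formed. The regioselectivity needed (oxygen at C4a, carbon at C11a) is secured by the C1 alkoxy group, whose inductive pull distorts the aryne so that nucleophiles attack the distal carbon and the negative charge builds up next to oxygen, a bias expected to outweigh the steric demand of the C4 prenyl group. The chemoselectivity needed is secured by substrate and medium: C5a-O is the only unprotected oxygen of 13, ring A has no free CH that could undergo Kolbe-Schmitt carboxylation, binding of CO2 to the hindered phenoxide is reversible, and KH, KF and THF offer no proton, so that 26 can be quenched only by slow C-H transfer from a prenyl methylene, which capture by CO2 at saturation should outrun. A slight excess of 24 over 22 keeps the hindered carboxylate 27 from competing for the aryne.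

Step 15
Reactants: 28 seco-acid
Product: 30 2-{[5,8-dihydroxy-2,2-dimethyl-7-(3-methylbut-2-enyl)-2H-chromen-6-yl]oxy}-4,6-dihydroxy-3-(3-methylbut-2-enyl)benzoic acid, via pentasilyl derivative 29 (not isolated)
Conditions: Me3SiOTf, 2,2'-bipyridyl, MeCN, 0 °C → rt, Ar; then degassed H2O, rt; used crude
Reagents that add atoms: none
Why: Aromatic MOM ethers are converted by Me3SiOTf buffered with 2,2'-bipyridyl into aryl silyl ethers that water hydrolyses (Lewis-acid acetal cleavage under near-neutral conditions), so no strong protic acid is present that could decarboxylate the phloroglucinol-type acid, attack the chromene or cyclise the prenyl groups onto the new phenols.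

Step 16
Reactants: 30 tetrahydroxy seco-acid
Product: 32 target depsidone CNP0263700.0, via O-acylisourea 31 (not isolated)
Conditions: N,N'-dicyclohexylcarbodiimide, THF/toluene, high dilution, Ar, 0 °C → rt
Reagents that add atoms: none
Why: Carbodiimide lactonisation of 2-(2-hydroxyaryloxy)benzoic acids is the classical depsidone ring closure, and in O-acylisourea 31 only the C9a hydroxyl can reach C11 (7-exo-trig acyl substitution), whereas the other phenols could react only between molecules, which dilution suppresses.

**Compound list**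

1 | 1,2,4,5-tetramethoxybenzene | COc1cc(OC)c(OC)cc1OC | starting material
2 | prenyl bromide (1-bromo-3-methylbut-2-ene) | CC(C)=CCBr | starting material
3 | 2,3,5,6-tetramethoxyphenyllithium | [Li]c1c(OC)c(OC)cc(OC)c1OC | intermediate
4 | 1,2,4,5-tetramethoxy-3-(3-methylbut-2-enyl)benzene | COc1cc(OC)c(OC)c(CC=C(C)C)c1OC | intermediate
5 | 2,5-dimethoxy-3-(3-methylbut-2-enyl)-1,4-benzoquinone | COC1=CC(=O)C(OC)=C(CC=C(C)C)C1=O | intermediate
6 | 2,5-dihydroxy-3-(3-methylbut-2-enyl)-1,4-benzoquinone | O=C1C=C(O)C(=O)C(CC=C(C)C)=C1O | intermediate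
7 | 3-methylbut-2-enal | CC(C)=CC=O | starting material
8 | oxatriene 5-hydroxy-3-(3-methylbut-2-enylidene)-6-(3-methylbut-2-enyl)cyclohex-5-ene-1,2,4-trione | O=C1C(=CC=C(C)C)C(=O)C(=O)C(CC=C(C)C)=C1O | intermediate
9 | 6-hydroxy-2,2-dimethyl-7-(3-methylbut-2-enyl)-2H-chromene-5,8-dione | CC1(C)C=CC2=C(O1)C(=O)C(CC=C(C)C)=C(O)C2=O | intermediate
10 | 6-(allyloxy)-2,2-dimethyl-7-(3-methylbut-2-enyl)-2H-chromene-5,8-dione | CC1(C)C=CC2=C(O1)C(=O)C(CC=C(C)C)=C(OCC=C)C2=O | intermediate
11 | 6-(allyloxy)-2,2-dimethyl-7-(3-methylbut-2-enyl)-2H-chromene-5,8-diol | CC1(C)C=Cc2c(O1)c(O)c(CC=C(C)C)c(OCC=C)c2O | intermediate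
12 | 6-(allyloxy)-5,8-bis(methoxymethoxy)-2,2-dimethyl-7-(3-methylbut-2-enyl)-2H-chromene | CC1(C)C=Cc2c(O1)c(OCOC)c(CC=C(C)C)c(OCC=C)c2OCOC | intermediate
13 | ring A phenol, 5,8-bis(methoxymethoxy)-2,2-dimethyl-7-(3-methylbut-2-enyl)-2H-chromen-6-ol | Oc1c(CC=C(C)C)c(OCOC)c2OC(C)(C)C=Cc2c1OCOC | intermediate
14 | phloroglucinol | Oc1cc(O)cc(O)c1 | starting material
15 | 3,5-bis(methoxymethoxy)phenol | COCOc1cc(O)cc(OCOC)c1 | intermediate
16 | 3,5-bis(methoxymethoxy)phenyl N,N-diethylcarbamate | CCN(CC)C(=O)Oc1cc(OCOC)cc(OCOC)c1 | intermediate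
17 | 2-lithio-3,5-bis(methoxymethoxy)phenyl N,N-diethylcarbamate | CCN(CC)C(=O)Oc1cc(OCOC)cc(OCOC)c1[Li] | intermediate
18 | 3,5-bis(methoxymethoxy)-2-(trimethylsilyl)phenyl N,N-diethylcarbamate | CCN(CC)C(=O)Oc1cc(OCOC)cc(OCOC)c1[Si](C)(C)C | intermediate
19 | 2-lithio-3,5-bis(methoxymethoxy)-6-(trimethylsilyl)phenyl N,N-diethylcarbamate | CCN(CC)C(=O)Oc1c([Li])c(OCOC)cc(OCOC)c1[Si](C)(C)C | intermediate
20 | 3,5-bis(methoxymethoxy)-2-(3-methylbut-2-enyl)-6-(trimethylsilyl)phenyl N,N-diethylcarbamate | CCN(CC)C(=O)Oc1c(CC=C(C)C)c(OCOC)cc(OCOC)c1[Si](C)(C)C | intermediate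
21 | 3,5-bis(methoxymethoxy)-2-(3-methylbut-2-enyl)-6-(trimethylsilyl)phenol | Oc1c(CC=C(C)C)c(OCOC)cc(OCOC)c1[Si](C)(C)C | intermediate
22 | ring B silyl triflate, 3,5-bis(methoxymethoxy)-2-(3-methylbut-2-enyl)-6-(trimethylsilyl)phenyl trifluoromethanesulfonate | C[Si](C)(C)c1c(OCOC)cc(OCOC)c(CC=C(C)C)c1OS(=O)(=O)C(F)(F)F | intermediate
23 | carbon dioxide | O=C=O | starting material
24 | potassium phenoxide of 13 | [K+].[O-]c1c(CC=C(C)C)c(OCOC)c2OC(C)(C)C=Cc2c1OCOC | intermediate
25 | aryne 3,5-bis(methoxymethoxy)-6-(3-methylbut-2-enyl)-1,2-didehydrobenzene (C4a-C11a triple bond) | C1#CC(CC=C(C)C)=C(OCOC)C=C1OCOC | intermediate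
26 | C11a-arylpotassium of the diaryl ether | [K]c1c(OCOC)cc(OCOC)c(CC=C(C)C)c1Oc1c(CC=C(C)C)c(OCOC)c2OC(C)(C)C=Cc2c1OCOC | intermediate
27 | potassium salt of seco-acid 28 | [K+].[O-]C(=O)c1c(OCOC)cc(OCOC)c(CC=C(C)C)c1Oc1c(CC=C(C)C)c(OCOC)c2OC(C)(C)C=Cc2c1OCOC | intermediate
28 | seco-acid, 2-{[5,8-bis(methoxymethoxy)-2,2-dimethyl-7-(3-methylbut-2-enyl)-2H-chromen-6-yl]oxy}-4,6-bis(methoxymethoxy)-3-(3-methylbut-2-enyl)benzoic acid | OC(=O)c1c(OCOC)cc(OCOC)c(CC=C(C)C)c1Oc1c(CC=C(C)C)c(OCOC)c2OC(C)(C)C=Cc2c1OCOC | intermediate
29 | trimethylsilyl ester tetrakis(trimethylsilyl) ether of 30 | C[Si](C)(C)OC(=O)c1c(O[Si](C)(C)C)cc(O[Si](C)(C)C)c(CC=C(C)C)c1Oc1c(CC=C(C)C)c(O[Si](C)(C)C)c2OC(C)(C)C=Cc2c1O[Si](C)(C)C | intermediate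
30 | 2-{[5,8-dihydroxy-2,2-dimethyl-7-(3-methylbut-2-enyl)-2H-chromen-6-yl]oxy}-4,6-dihydroxy-3-(3-methylbut-2-enyl)benzoic acid | OC(=O)c1c(O)cc(O)c(CC=C(C)C)c1Oc1c(CC=C(C)C)c(O)c2OC(C)(C)C=Cc2c1O | intermediate
31 | O-acylisourea from 30 and N,N'-dicyclohexylcarbodiimide | O=C(OC(=NC1CCCCC1)NC1CCCCC1)c1c(O)cc(O)c(CC=C(C)C)c1Oc1c(CC=C(C)C)c(O)c2OC(C)(C)C=Cc2c1O | intermediate
32 | target depsidone CNP0263700.0 (C1, C3, C7 hydroxyls; C4, C6 prenyl groups; 2,2-dimethylpyran on C8/C9) | CC(C)=CCc1c(O)c2c(c3c1Oc1c(CC=C(C)C)c(O)cc(O)c1C(=O)O3)C=CC(C)(C)O2 | target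

**Step count**

Total step count: 16.
Longest linear sequence: 10 steps (steps 1-7, then 14, 15 and 16). The ring B branch has 6 steps before the union.

**Steps most likely to fail**

**Step 14.**
- What may go wrong: the C11a aryl anion may be protonated (by traces of water or by proton transfer from the neighbouring prenyl methylene) before it is carboxylated. CO2 may tie up the phenoxide too strongly. The phenoxide may attack sulfur of the triflate instead of the aryne.
- Fallback, from 13 and 22, back at 28: the two bonds are made one after the other by known reactions.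
 - CsF in MeCN, with the solvent as proton source, should give by ordinary aryne O-arylation the C11a-unsubstituted diaryl ether F1.
 - n-BuLi in THF metalates its most acidic ring position, C2 between the two MOM ethers, and Me3SiCl blocks it to give the C2-silylated diaryl ether F2.
 - A second directed ortho-metalation (s-BuLi, TMEDA, -78 °C) is then left with C11a only, between the C1 MOM ether and O5. A CO2 quench gives the C2-silylated seco-acid F3.
 - n-Bu4NF in wet THF removes the blocking silyl group by protodesilylation, and the route is rejoined at 28.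

**Step 15.**
- What may go wrong: the electron-rich acid may lose CO2 by protodecarboxylation once its ortho and para oxygens are free. The liberated C7/C9a hydroquinone may be oxidised by air. The prenyl groups may cyclise onto the new phenols.
- Fallback, from 28, back at 32: the carboxyl group is activated before the phenols are freed.
 - N-ethyl-N'-(3-dimethylaminopropyl)carbodiimide hydrochloride, pentafluorophenol and catalytic DMAP in CH2Cl2 should give the pentafluorophenyl ester of the seco-acid F4, which cannot decarboxylate.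
 - The same Me3SiOTf/2,2'-bipyridyl treatment followed by water gives the tetrahydroxy pentafluorophenyl ester F5.
 - i-Pr2NEt at high dilution under argon then closes the lactone by intramolecular transesterification through the C9a hydroxyl. Compound 30 and step 16 are bypassed and the route is rejoined at 32.

**Step 11.**
- What may go wrong: metalation may occur at the wrong ring position (C2, between the two MOM ethers). The carbamoyl group may migrate (anionic ortho-Fries) on warming. Allylic transposition may occur during C-C bond formation.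
- Fallback, from 18, back at 21: the prenyl group is delivered by a sigmatropic shift instead of a metalation.
 - LiAlH4 in THF cleaves the carbamate to 3,5-bis(methoxymethoxy)-2-(trimethylsilyl)phenol F6.
 - Tsuji-Trost-type O-alkylation with tert-butyl 2-methylbut-3-en-2-yl carbonate and Pd(PPh3)4 in THF at 0 °C gives the 1,1-dimethylallyl aryl ether F7.
 - Heating in toluene at 110 °C triggers the aromatic Claisen rearrangement to the only free ortho position (C4). Allyl inversion delivers the prenyl group and gives 21, so that steps 11 and 12 are replaced.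

**Further compounds**

F1 | step 14 | 6-[3,5-bis(methoxymethoxy)-2-(3-methylbut-2-enyl)phenoxy]-5,8-bis(methoxymethoxy)-2,2-dimethyl-7-(3-methylbut-2-enyl)-2H-chromene | COCOc1cc(OCOC)c(CC=C(C)C)c(c1)Oc1c(CC=C(C)C)c(OCOC)c2OC(C)(C)C=Cc2c1OCOC
F2 | step 14 | 6-[3,5-bis(methoxymethoxy)-2-(3-methylbut-2-enyl)-4-(trimethylsilyl)phenoxy]-5,8-bis(methoxymethoxy)-2,2-dimethyl-7-(3-methylbut-2-enyl)-2H-chromene | COCOc1cc(Oc2c(CC=C(C)C)c(OCOC)c3OC(C)(C)C=Cc3c2OCOC)c(CC=C(C)C)c(OCOC)c1[Si](C)(C)C
F3 | step 14 | 2-{[5,8-bis(methoxymethoxy)-2,2-dimethyl-7-(3-methylbut-2-enyl)-2H-chromen-6-yl]oxy}-4,6-bis(methoxymethoxy)-3-(3-methylbut-2-enyl)-5-(trimethylsilyl)benzoic acid | COCOc1c(C(=O)O)c(Oc2c(CC=C(C)C)c(OCOC)c3OC(C)(C)C=Cc3c2OCOC)c(CC=C(C)C)c(OCOC)c1[Si](C)(C)C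
F4 | step 15 | pentafluorophenyl ester of seco-acid 28 | O=C(Oc1c(F)c(F)c(F)c(F)c1F)c1c(OCOC)cc(OCOC)c(CC=C(C)C)c1Oc1c(CC=C(C)C)c(OCOC)c2OC(C)(C)C=Cc2c1OCOC
F5 | step 15 | pentafluorophenyl ester of tetrahydroxy acid 30 | O=C(Oc1c(F)c(F)c(F)c(F)c1F)c1c(O)cc(O)c(CC=C(C)C)c1Oc1c(CC=C(C)C)c(O)c2OC(C)(C)C=Cc2c1O
F6 | step 11 | 3,5-bis(methoxymethoxy)-2-(trimethylsilyl)phenol | Oc1cc(OCOC)cc(OCOC)c1[Si](C)(C)C
F7 | step 11 | 1,5-bis(methoxymethoxy)-3-(2-methylbut-3-en-2-yloxy)-2-(trimethylsilyl)benzene | C=CC(C)(C)Oc1cc(OCOC)cc(OCOC)c1[Si](C)(C)C
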